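**Retrosynthetic overview**

1. Target 14 comes from silyl ether 13 by desilylation. Compound 13 is cut at the bond between C2 of ring C (the pyranone) and C6 of the chromene (ring B), which gives aryl bromide 7 (fragment 1) and the benzofuran-fused cyclopropanol 12 (fragment 2).
2. Enabling feature: C2 of ring C is α to the ring oxygen O1 and 1,3 to the C4 carbonyl through C3. The C2/C4 pair can therefore be stored as the fusion bond of a cyclopropanol on a five-membered benzofuran, with C3 as the cyclopropane CH2. Oxidative β-scission of that strained bond releases an O1-stabilized C2 radical and the C4 ketone together.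
3. Key step: enantioselective photoredox/nickel ring-expansion arylation of 12 with 7. It forms the C2–C6 bond, enlarges the furanoid ring to the six-membered ring C and sets C2 as (S).
4. Fragment 2 comes from 6-hydroxybenzofuran-3(2H)-one (ring A bought) by silylation, silyl enol ether formation and Simmons–Smith cyclopropanation. Fragment 1 comes from 4-bromophenol (ring B bought) by ortho-prenylation, propargyl ether formation and thermal Claisen/oxa-6π closure.
5. Order of ring formation: pyran ring D of the chromene (step 3), the temporary cyclopropane (step 6), ring C by ring expansion (step 7).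

Key step: step 7

Assumption: the sense of induction of the chiral nickel catalyst in step 7 cannot be derived with certainty from precedent; whichever ligand antipode delivers (2S) is the one used.

**Route**

Step 1
Reactants: 1 4-bromophenol; 2 1-bromo-3-methylbut-2-ene (prenyl bromide)
Product: 3 4-bromo-2-(3-methylbut-2-en-1-yl)phenol
Conditions: NaH, toluene, 0 °C to rt
Reagents that add atoms: none
Why: Ortho-selective C-prenylation of a sodium phenoxide in a non-polar solvent (C-alkylation of the tight ion pair) should place the prenyl group next to the hydroxyl, the para position being blocked by bromine.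

Step 2
Reactants: 3 4-bromo-2-(3-methylbut-2-en-1-yl)phenol; 4 3-chloro-3-methylbut-1-yne
Product: 5 4-bromo-1-[(2-methylbut-3-yn-2-yl)oxy]-2-(3-methylbut-2-en-1-yl)benzene
Conditions: CuCl2·2H2O (cat.), DBU, MeCN, 0 °C
Reagents that add atoms: none
Why: Copper-catalyzed propargylic etherification of a phenol with a tertiary propargylic chloride is the standard entry to aryl 1,1-dimethylpropargyl ethers and should leave the aryl bromide and the prenyl group untouched.

Step 3
Reactants: 5 4-bromo-1-[(2-methylbut-3-yn-2-yl)oxy]-2-(3-methylbut-2-en-1-yl)benzene
Product: 7 6-bromo-2,2-dimethyl-8-(3-methylbut-2-en-1-yl)-2H-chromene, via allenylphenol 6 (not isolated)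
Conditions: o-xylene, 145 °C
Reagents that add atoms: none
Why: Thermal aryl propargyl ether Claisen rearrangement to the only free ortho carbon, tautomerization to allenylphenol 6, 1,5-hydrogen shift to the ortho-quinone methide and oxa-6π electrocyclization should close the pyran ring D of the 2,2-dimethylchromene.

Step 4
Reactants: 8 6-hydroxybenzofuran-3(2H)-one
Product: 9 6-[(triisopropylsilyl)oxy]benzofuran-3(2H)-one
Conditions: TIPSCl, imidazole, DMF, 0 °C to rt
Reagents that add atoms: triisopropylsilyl chloride CC(C)[Si](Cl)(C(C)C)C(C)C
Why: Imidazole-mediated silylation of the acidic phenol should mask the future 7-hydroxyl as a base-robust, fluoride-labile triisopropylsilyl ether without touching the ketone.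

Step 5
Reactants: 9 6-[(triisopropylsilyl)oxy]benzofuran-3(2H)-one
Product: 10 triisopropyl{[3-(trimethylsilyloxy)-1-benzofuran-6-yl]oxy}silane
Conditions: TMSOTf, Et3N, CH2Cl2, 0 °C
Reagents that add atoms: trimethylsilyl trifluoromethanesulfonate C[Si](C)(C)OS(=O)(=O)C(F)(F)F
Why: Soft enolization and O-silylation should give the silyl enol ether, here the aromatic 3-silyloxybenzofuran, whose C2=C3 bond is a doubly oxygenated, electron-rich alkene.

Step 6
Reactants: 10 triisopropyl{[3-(trimethylsilyloxy)-1-benzofuran-6-yl]oxy}silane
Product: 12 rac-(1aR,6bS)-4-[(triisopropylsilyl)oxy]-1a,6b-dihydro-1H-cyclopropa[b][1]benzofuran-6b-ol, via trimethylsilyl ether 11 (not isolated)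
Conditions: Et2Zn, CH2I2, CH2Cl2, 0 °C to rt; pyridine quench; then K2CO3 (cat.), MeOH, 0 °C
Reagents that add atoms: diiodomethane ICI
Why: Simmons–Smith cyclopropanation of the silyl enol ether with the Et2Zn/CH2I2 carbenoid (cis ring fusion is the only one possible, the product is racemic and both of its stereocenters are erased in step 7), followed by mild methanolysis of the tertiary trimethylsilyl ether while the unactivated aryl triisopropylsilyl ether persists, should give the cyclopropanol.

Step 7
Reactants: 7 6-bromo-2,2-dimethyl-8-(3-methylbut-2-en-1-yl)-2H-chromene (fragment 1); 12 rac-(1aR,6bS)-4-[(triisopropylsilyl)oxy]-1a,6b-dihydro-1H-cyclopropa[b][1]benzofuran-6b-ol (fragment 2)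
Product: 13 (2S)-2-[2,2-dimethyl-8-(3-methylbut-2-en-1-yl)-2H-chromen-6-yl]-7-[(triisopropylsilyl)oxy]-2,3-dihydro-4H-chromen-4-one
Conditions: 4CzIPN (2 mol %), NiBr2(MeOCH2CH2OMe) (10 mol %), C2-symmetric 4,4'-dibenzyl-2,2'-bi(2-oxazoline) (12 mol %, using the enantiomer that gives (2S)-13), 2,4,6-collidine, DMA, 450 nm LEDs, 20 °C
Reagents that add atoms: none
Why: Proposed new method: Photoexcited 4CzIPN should oxidize the collidine-bound, electron-rich aryl cyclopropanol of 12 by proton-coupled electron transfer to the cyclopropoxy radical, whose β-scission breaks the ring-fusion bond C6b–C1a and leaves the 4-oxochroman-2-yl radical, which is trapped by the arylnickel bromide formed from 7 and zerovalent nickel, so that reductive elimination from trivalent nickel forms the C6(chromene)–C2 bond while the reduced photocatalyst returns monovalent nickel to zerovalent nickel. The closest known reaction types are the dual photoredox and nickel ring-opening arylation of cyclopropanols to β-aryl ketones, the ring-enlarging oxidative opening of bicyclo[n.1.0]alkan-1-ols to β-keto radicals, and the enantioselective nickel-catalyzed arylation of α-oxy radicals under chiral bis(oxazoline) control, and their merger on a benzofuran-fused cyclopropanol is what is new. Ring C is not closed by a cyclization but arises by one-carbon ring expansion of the five-membered furanoid ring, the cyclopropane CH2 becoming C3 and the former fusion bond being traded for the C4 carbonyl. The only new stereocenter, C2, is set under catalyst control by the C2-symmetric bis(oxazoline) ligand on nickel during radical capture and reductive elimination, and because the radical is planar both enantiomers of racemic 12 should converge on (2S)-13. The step needs scission of the fusion bond instead of the external cyclopropane bond, which the stabilization of the C2 radical by the O1 lone pair and the larger strain relief should secure, and it needs reductive elimination to outrun β-hydride loss to the chromone, radical addition to the prenyl and chromene alkenes and base-induced racemization, for which fast capture by nickel, the nucleophilic character of the α-oxy radical and the weak base collidine are relied on.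

Step 8
Reactants: 13 (2S)-2-[2,2-dimethyl-8-(3-methylbut-2-en-1-yl)-2H-chromen-6-yl]-7-[(triisopropylsilyl)oxy]-2,3-dihydro-4H-chromen-4-one
Product: 14 (2S)-2-[2,2-dimethyl-8-(3-methylbut-2-en-1-yl)-2H-chromen-6-yl]-7-hydroxy-2,3-dihydro-4H-chromen-4-one (the target abyssinone)
Conditions: Bu4NF, AcOH (1:1), THF, 0 °C
Reagents that add atoms: none
Why: Fluoride cleavage of the aryl silyl ether, buffered with acetic acid so that no phenoxide or enolate can trigger retro-oxa-Michael ring opening and racemization at C2, should free the 7-hydroxyl without touching the prenyl and chromene alkenes.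

**Compound list**

1 | 4-bromophenol | Oc1ccc(Br)cc1 | starting material
2 | 1-bromo-3-methylbut-2-ene (prenyl bromide) | CC(C)=CCBr | starting material
3 | 4-bromo-2-(3-methylbut-2-en-1-yl)phenol | CC(C)=CCc1cc(Br)ccc1O | intermediate
4 | 3-chloro-3-methylbut-1-yne | C#CC(C)(C)Cl | starting material
5 | 4-bromo-1-[(2-methylbut-3-yn-2-yl)oxy]-2-(3-methylbut-2-en-1-yl)benzene | CC(C)=CCc1cc(Br)ccc1OC(C)(C)C#C | intermediate
6 | 4-bromo-2-(3-methylbuta-1,2-dien-1-yl)-6-(3-methylbut-2-en-1-yl)phenol (allenylphenol) | CC(C)=CCc1cc(Br)cc(C=C=C(C)C)c1O | intermediate (not isolated)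
7 | 6-bromo-2,2-dimethyl-8-(3-methylbut-2-en-1-yl)-2H-chromene | CC(C)=CCc1cc(Br)cc2C=CC(C)(C)Oc12 | intermediate
8 | 6-hydroxybenzofuran-3(2H)-one | O=C1COc2cc(O)ccc12 | starting material
9 | 6-[(triisopropylsilyl)oxy]benzofuran-3(2H)-one | O=C1COc2cc(O[Si](C(C)C)(C(C)C)C(C)C)ccc12 | intermediate
10 | triisopropyl{[3-(trimethylsilyloxy)-1-benzofuran-6-yl]oxy}silane | C[Si](C)(C)Oc1coc2cc(O[Si](C(C)C)(C(C)C)C(C)C)ccc12 | intermediate
11 | rac-(1aR,6bS)-6b-(trimethylsilyloxy)-4-[(triisopropylsilyl)oxy]-1a,6b-dihydro-1H-cyclopropa[b][1]benzofuran (cis-fused, racemic, one enantiomer drawn) | C[Si](C)(C)O[C@]12C[C@H]1Oc1cc(O[Si](C(C)C)(C(C)C)C(C)C)ccc12 | intermediate (not isolated)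
12 | rac-(1aR,6bS)-4-[(triisopropylsilyl)oxy]-1a,6b-dihydro-1H-cyclopropa[b][1]benzofuran-6b-ol (cis-fused, racemic, one enantiomer drawn; cyclopropane across the former C2–C3 bond of the benzofuran, OH on the carbon bound to the arene) | O[C@]12C[C@H]1Oc1cc(O[Si](C(C)C)(C(C)C)C(C)C)ccc12 | intermediate
13 | (2S)-2-[2,2-dimethyl-8-(3-methylbut-2-en-1-yl)-2H-chromen-6-yl]-7-[(triisopropylsilyl)oxy]-2,3-dihydro-4H-chromen-4-one | CC(C)=CCc1cc([C@@H]2CC(=O)c3ccc(O[Si](C(C)C)(C(C)C)C(C)C)cc3O2)cc2c1OC(C)(C)C=C2 | intermediate
14 | (2S)-2-[2,2-dimethyl-8-(3-methylbut-2-en-1-yl)-2H-chromen-6-yl]-7-hydroxy-2,3-dihydro-4H-chromen-4-one | CC(C)=CCc1cc([C@@H]2CC(=O)c3ccc(O)cc3O2)cc2c1OC(C)(C)C=C2 | target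

**Step count and risks**

Total step count: 8. Longest linear sequence: 5 steps (steps 1, 2, 3, 7, 8 or steps 4, 5, 6, 7, 8).

Steps most likely to fail:

1. Step 7 (proposed new method). What may go wrong:
   - weak enantiofacial discrimination when the C2 radical is captured at nickel;
   - polar opening of a nickel cyclopropoxide at the external cyclopropane bond instead of radical scission of the fusion bond;
   - β-hydride loss from the alkylnickel species towards the chromone;
   - simple protonation or reduction of the radical to the unarylated chromanone.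

   Fallback (known chemistry, same bond): it sets out from 7. Bromine–lithium exchange (n-BuLi, THF, −78 °C), quench with B(OiPr)3 and aqueous NH4Cl should give [2,2-dimethyl-8-(3-methylbut-2-en-1-yl)-2H-chromen-6-yl]boronic acid F1. Purchased 7-hydroxy-4H-chromen-4-one F2 would be silylated (TIPSCl, imidazole, DMF) to 7-[(triisopropylsilyl)oxy]-4H-chromen-4-one F3. Enantioselective conjugate addition of F1 to F3 (Pd(OCOCF3)2, (R)-t-BuPyOx or its antipode as required for 2S, NH4PF6, H2O, ClCH2CH2Cl, 60 °C) is the established divalent-palladium-catalyzed 1,4-addition of arylboronic acids to chromones. It should form the same C6–C2 bond and come back to the route at 13.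

2. Step 6. What may go wrong:
   - sluggish methylene transfer to the heteroaromatic enol ether;
   - opening of the 1,2-dioxygenated cyclopropane by zinc Lewis acids;
   - base-induced homoenolate or Grob-type fragmentation of the free cyclopropanol during methanolysis;
   - partial loss of the aryl silyl ether.

   Fallback: it sets out from 10. Bromination of the silyl enol ether (NBS, THF, −78 °C) should give 2-bromo-6-[(triisopropylsilyl)oxy]benzofuran-3(2H)-one F4. Treatment with Sm and CH2I2 (THF, −78 °C to rt, NH4Cl quench) is the known cyclopropanol synthesis from α-halo ketones, in which a samarium enolate is cyclopropanated in the flask by the samarium carbenoid. It should deliver the free cyclopropanol without a silyl ether and without basic methanolysis, and come back to the route at 12.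

3. Step 1. What may go wrong:
   - O-alkylation competing with ortho C-alkylation;
   - over-alkylation;
   - cyclization of the ortho-prenylphenol to the chromane on acidic handling.

   Fallback: it sets out from 1. Copper-catalyzed etherification with 4 (CuCl2·2H2O cat., DBU, MeCN, 0 °C) should give 1-bromo-4-[(2-methylbut-3-yn-2-yl)oxy]benzene F5. Semihydrogenation (H2, Pb-poisoned Pd/CaCO3, quinoline, EtOAc) should give 1-bromo-4-[(2-methylbut-3-en-2-yl)oxy]benzene F6. Aromatic Claisen rearrangement (N,N-diethylaniline, 130 °C) should then move the allyl unit to the ortho carbon with allylic inversion, so that the prenyl group arrives regiospecifically, and come back to the route at 3.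

Further compounds
F1 | step 7 | [2,2-dimethyl-8-(3-methylbut-2-en-1-yl)-2H-chromen-6-yl]boronic acid | CC(C)=CCc1cc(B(O)O)cc2C=CC(C)(C)Oc12
F2 | step 7 | 7-hydroxy-4H-chromen-4-one (purchased) | O=c1ccoc2cc(O)ccc12
F3 | step 7 | 7-[(triisopropylsilyl)oxy]-4H-chromen-4-one | O=c1ccoc2cc(O[Si](C(C)C)(C(C)C)C(C)C)ccc12
F4 | step 6 | 2-bromo-6-[(triisopropylsilyl)oxy]benzofuran-3(2H)-one (racemic) | O=C1C(Br)Oc2cc(O[Si](C(C)C)(C(C)C)C(C)C)ccc12
F5 | step 1 | 1-bromo-4-[(2-methylbut-3-yn-2-yl)oxy]benzene | Brc1ccc(OC(C)(C)C#C)cc1
F6 | step 1 | 1-bromo-4-[(2-methylbut-3-en-2-yl)oxy]benzene | Brc1ccc(OC(C)(C)C=C)cc1
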